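**Comparison.** The precatalyst is compared here at fixed conversion, not at a fixed clock time. The flask differs from Tuesday's run in one charge: it holds half the precatalyst.

the same everywhere: left-handed substrate 1.5 M; right-handed substrate 1.5 M
- Sunday's: coupling partner 0.75 M; precatalyst 38 mM; run made earlier
- Wednesday's: coupling partner 1.1 M; precatalyst 38 mM; run made earlier
- Tuesday's: coupling partner 1.5 M; precatalyst 76 mM; run made earlier
- flask: coupling partner 1.50 M; precatalyst 38 mM

| run | time / h | left-handed product / % | left-handed substrate / % |
|---|---|---|---|
| Sunday's | 2.50 | 0 | 48.9 |
| Sunday's | 6.00 | 0 | 48.2 |
| Sunday's | 12.0 | 0.7 | 47.6 |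
| Sunday's | 20.0 | 3.2 | 45.0 |
| Wednesday's | 1.33 | 1.4 | 48.6 |
| Wednesday's | 3.00 | 0 | 50.6 |
| Wednesday's | 8.00 | 4.0 | 48.8 |
| Wednesday's | 20.0 | 6.7 | 42.9 |
| Tuesday's | 2.50 | 1.6 | 48.8 |
| Tuesday's | 6.00 | 2.8 | 46.8 |
| Tuesday's | 12.0 | 11.9 | 39.9 |
| Tuesday's | 20.0 | 16.6 | 33.1 |

(each reading ± 1 percentage point)

- catalyst is single-handed; left-handed substrate and right-handed substrate are mirror images of each other, charged as a racemate, each of them at the stated concentration
- the numbers in the tables scatter with a standard deviation of 1 percentage point

- factor on the rate of making left-handed product when 5.0% of the left-handed substrate and right-handed substrate together are converted if precatalyst is charged twice over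
- factor on the rate when 5.0% of the left-handed substrate and right-handed substrate together are converted if precatalyst is charged at 200 mM instead

**Slow start.** Sunday's run shows 0% left-handed product at 6.00 h but 3.2% at 20.0 h. This induction period is read here as catalyst being made from precatalyst during the run.

**First way.** Suppose catalyst grows in proportion to load and to time. The rate then goes with load times time, and product with load times the square of time. A fixed conversion arrives sooner by the square root of the load ratio, so the rate there rises by that same root. This gives the doubling factor, the gain in rate at fixed conversion per doubling of load, 1.41.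

**Second way.** If product goes with load times time to a power m, the doubling factor is 2 to the power one over m. Tuesday's left-handed product from 6.00 h to 12.0 h reads m as 2.09, hence a factor of 1.39. This is a loose reading: the 2.8% carries a scatter of 1 point, and the mark of 5.0% counts both substrates together, while this span follows left-handed product alone. Its nearness to 1.41 therefore confirms nothing, and the reckoning here rests on the first way.

**Forecast.** The forecast takes a precatalyst order of 0.7 and gives 1.6 and 3.2, warning that “this is an extrapolation beyond the tested range”. The reckoning here differs: 1.41 and, over 2.40 doublings, 2.29.

**Result.** The simulation gives 1.49 and 2.52.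

    coupling partner + catalyst + left-handed substrate → catalyst + left-handed product (k = 2.97 L² mol⁻² h⁻¹)
    coupling partner + catalyst + right-handed substrate → catalyst + right-handed product (k = 1.65 L² mol⁻² h⁻¹)
    coupling partner → decomposed reagent (k = 0.0159 h⁻¹)
    coupling partner + precatalyst → catalyst + spent reagent (k = 0.0115 L mol⁻¹ h⁻¹)

At 7.58 h the flask holds 11.2% of its catalyst as catalyst and 88.8% as precatalyst. For the 200 mM flask, the doubling factor taken over 2.40 doublings gives 2.29, less than the 2.52 found.

The earlier runs and the new flask are simulated with constants of no real substance, noise included.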